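**Retrosynthetic overview**

1. The strategy rests on C2 and C5 of the oxolane. Both are benzylic to electron-rich rings, and the free 4-OH of the 4-hydroxy-3,5-dimethoxyphenyl ring makes C5 the exocyclic terminus of a p-quinone methide. O1 is therefore inserted last: O1–C2 and O1–C5 are cut back to water and a dibenzylbutane with two benzylic CH2 groups.
2. The oxolane is the only ring formed, and it is closed in the final step. C2 and C5 are set there under the cis-dimethyl pair C3/C4, which is never touched.
3. The dibenzylbutane is pseudo-meso (chiral only because its two aryl groups differ). Its methyl centres therefore come from meso-2,3-dimethylsuccinic acid, and the absolute configuration is decided by which anhydride carbonyl receives which aryl group.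
4. The veratryl group goes on first (rhodium-catalysed desymmetrising arylation of the meso anhydride, then ketone hydrogenolysis). The O-benzyl syringyl group goes on second (Weinreb amide plus Grignard reagent), so that one final hydrogenolysis removes the ketone oxygen and the benzyl group together.

Key step: step 8

Assumption: one enantiomer of the Taddol phosphoramidite is taken to direct the aryl group to the anhydride carbonyl next to the (S)-methine; the sense of induction is to be established on the first run.

**Step 1**
Reactants: 1 meso-2,3-dimethylsuccinic acid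
Product: 2 (3R,4S)-3,4-dimethyloxolane-2,5-dione (the cis or meso anhydride)
Conditions: AcCl (neat), reflux; evaporation
Reagents that add atoms: none
Why: Cyclodehydration of a 1,4-diacid with acetyl chloride (mixed anhydride, then ring closure) gives the five-membered anhydride without touching the two methine centres, so the cis (meso) relationship is kept.

**Step 2**
Reactants: 2 (3R,4S)-3,4-dimethyloxolane-2,5-dione; 3 4-bromo-1,2-dimethoxybenzene
Product: 6 (2R,3S)-4-(3,4-dimethoxyphenyl)-2,3-dimethyl-4-oxobutanoic acid, via aryllithium 4 (not isolated), via arylzinc triflate 5 (not isolated)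
Conditions: 3, n-BuLi, THF, −78 °C; Zn(OTf)2, −78 °C → rt; then 2, [Rh(cod)Cl]2 (4 mol%), Taddol-PNMe2 (8 mol%, the enantiomer that furnishes 6), THF–DMF, 50 °C; 1 M HCl work-up
Reagents that add atoms: none
Why: Enantioselective desymmetrising acyl cross-coupling (Negishi type) of a meso anhydride, in which monovalent rhodium inserts into the C–O bond of one enantiotopic carbonyl under control of the chiral phosphoramidite, the aryl group is transferred from zinc and reductive elimination gives the aryl ketone; no new stereocentre is formed, but the ligand places the aroyl group on the (S)-methine side and so fixes the absolute configuration of the whole route.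

**Step 3**
Reactants: 6 (2R,3S)-4-(3,4-dimethoxyphenyl)-2,3-dimethyl-4-oxobutanoic acid
Product: 8 (2R,3R)-4-(3,4-dimethoxyphenyl)-2,3-dimethylbutanoic acid, via benzylic alcohol 7 (not isolated)
Conditions: H2 (4 atm), 10% Pd/C, AcOH, HClO4 (cat.), rt → 40 °C
Reagents that add atoms: none
Why: Catalytic hydrogenolysis of an electron-rich aryl ketone (reduction to the benzylic alcohol, then acid-assisted benzylic C–O cleavage) removes the oxygen while the ring carries only methyl ethers, and the ketone should be reduced faster than its α-methine enolises, so both methyl centres are kept (the C3 descriptor changes only because the priorities change).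

**Step 4**
Reactants: 8 (2R,3R)-4-(3,4-dimethoxyphenyl)-2,3-dimethylbutanoic acid
Product: 10 (2R,3R)-4-(3,4-dimethoxyphenyl)-N-methoxy-N,2,3-trimethylbutanamide, via acyl imidazole 9 (not isolated)
Conditions: CDI, CH2Cl2, rt; then MeNH(OMe)·HCl, rt
Reagents that add atoms: N,O-dimethylhydroxylamine hydrochloride, CNOC.Cl
Why: Amide formation through the acyl imidazole (CDI activation) gives the N-methoxy-N-methylamide under near-neutral conditions that should leave the α-stereocentre intact.

**Step 5**
Reactants: 11 4-bromo-2,6-dimethoxyphenol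
Product: 12 2-(benzyloxy)-5-bromo-1,3-dimethoxybenzene
Conditions: BnBr, K2CO3, DMF, 60 °C
Reagents that add atoms: benzyl bromide, BrCc1ccccc1
Why: Williamson ether synthesis on the hindered but acidic phenol masks the hydroxyl for the Grignard step with a group that the later ketone hydrogenolysis removes at no extra cost.

**Step 6**
Reactants: 10 (2R,3R)-4-(3,4-dimethoxyphenyl)-N-methoxy-N,2,3-trimethylbutanamide; 12 2-(benzyloxy)-5-bromo-1,3-dimethoxybenzene
Product: 14 (2R,3R)-1-[4-(benzyloxy)-3,5-dimethoxyphenyl]-4-(3,4-dimethoxyphenyl)-2,3-dimethylbutan-1-one, via aryl Grignard reagent 13 (not isolated)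
Conditions: 12, Mg, THF, reflux; then 10, THF, 0 °C → rt; 1 M HCl work-up
Reagents that add atoms: none
Why: Weinreb ketone synthesis, in which the aryl Grignard reagent adds once to give a stable five-membered magnesium chelate that collapses to the ketone only on acidic work-up, so there is no over-addition and no enolisable ketone in the basic medium.

**Step 7**
Reactants: 14 (2R,3R)-1-[4-(benzyloxy)-3,5-dimethoxyphenyl]-4-(3,4-dimethoxyphenyl)-2,3-dimethylbutan-1-one
Product: 17 4-[(2S,3R)-4-(3,4-dimethoxyphenyl)-2,3-dimethylbutyl]-2,6-dimethoxyphenol, via debenzylated ketone 15 (not isolated), via benzylic alcohol 16 (not isolated)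
Conditions: H2 (4 atm), 10% Pd/C, AcOH–EtOAc (1:1), 40 °C
Reagents that add atoms: none
Why: One catalytic hydrogenolysis should perform O-debenzylation, ketone reduction and benzylic C–O cleavage (the last helped by the p-hydroxyl), and strong acid is left out so that the benzylic carbinol is hydrogenolysed before it can ionise and close onto the veratryl ring; the two methyl centres are not touched.

**Step 8**
Reactants: 17 4-[(2S,3R)-4-(3,4-dimethoxyphenyl)-2,3-dimethylbutyl]-2,6-dimethoxyphenol
Product: 21 (2S,3S,4R,5R)-2-(3,4-dimethoxyphenyl)-5-(4-hydroxy-3,5-dimethoxyphenyl)-3,4-dimethyloxolane, via quinone methide 18 (not isolated), via hydroxy quinone methide 19 (not isolated), via C2-epimeric oxolane 20 (not isolated)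
Conditions: DDQ (1.0 equiv, then 1.05 equiv), CH2Cl2–pH 7 phosphate buffer (10:1), 0 °C → rt; CH2Cl2 phase dried, then BF3·OEt2 (0.3 equiv), −20 °C
Reagents that add atoms: water, O
Why: The first equivalent of DDQ dehydrogenates the 4-alkyl-2,6-dimethoxyphenol to p-quinone methide 18 (C5 becomes its exocyclic terminus), the second abstracts hydride from the veratryl CH2 to give a p-methoxy-stabilised cation at C2, water is captured there (O1–C2) to give 19, and the new hydroxyl adds to the quinone methide (O1–C5), which rearomatises to the free phenol. The closest known reaction types are the DDQ oxidative cycloetherification of dibenzylbutane lignans and other p-alkoxyalkylarenes, and the hydration–cyclisation of lignan bis(quinone methides) to 2,5-diaryl-3,4-dimethyloxolanes. The one ring formed, the oxolane O1/C2–C5, closes by 5-exo-trig oxa-Michael addition. C5 is under thermodynamic control through reversible retro-oxa-Michael opening to the quinone methide and should settle with the syringyl group trans to the C4 methyl; C2 is fixed without reliable control when water adds to the planar cation, so epimer 20 is converged by BF3·OEt2, which ionises the veratryl C2–O1 bond reversibly, and the untouched cis-dimethyl pair C3/C4 makes the isomer with each aryl trans to its neighbouring methyl (aryls mutually cis) the energy minimum. The step needs oxygen capture to beat Friedel–Crafts closure to an aryltetralin and proton loss to a styrene, which the buffered wet medium, the non-nucleophilic quinoid state of the syringyl ring and the low temperature of the acid stage should secure; it also needs the product to escape a third oxidation, which rests on the two-equivalent stoichiometry and on the allylic strain that a tetrasubstituted exocyclic quinone methide or a planar 2-aryloxocarbenium ion would suffer next to the C3/C4 methyls.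

**Compound list**

1 | meso-2,3-dimethylsuccinic acid | C[C@@H](C(=O)O)[C@H](C)C(=O)O | starting material
2 | (3R,4S)-3,4-dimethyloxolane-2,5-dione (cis, meso) | C[C@@H]1C(=O)OC(=O)[C@@H]1C | intermediate
3 | 4-bromo-1,2-dimethoxybenzene | COc1ccc(Br)cc1OC | starting material
4 | (3,4-dimethoxyphenyl)lithium | COc1ccc([Li])cc1OC | intermediate
5 | (3,4-dimethoxyphenyl)zinc trifluoromethanesulfonate | COc1ccc([Zn]OS(=O)(=O)C(F)(F)F)cc1OC | intermediate
6 | (2R,3S)-4-(3,4-dimethoxyphenyl)-2,3-dimethyl-4-oxobutanoic acid | COc1ccc(C(=O)[C@@H](C)[C@@H](C)C(=O)O)cc1OC | intermediate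
7 | (2R,3S)-4-(3,4-dimethoxyphenyl)-4-hydroxy-2,3-dimethylbutanoic acid (both C4 epimers) | COc1ccc(C(O)[C@@H](C)[C@@H](C)C(=O)O)cc1OC | intermediate
8 | (2R,3R)-4-(3,4-dimethoxyphenyl)-2,3-dimethylbutanoic acid | COc1ccc(C[C@@H](C)[C@@H](C)C(=O)O)cc1OC | intermediate
9 | 1-[(2R,3R)-4-(3,4-dimethoxyphenyl)-2,3-dimethylbutanoyl]imidazole | COc1ccc(C[C@@H](C)[C@@H](C)C(=O)n2ccnc2)cc1OC | intermediate
10 | (2R,3R)-4-(3,4-dimethoxyphenyl)-N-methoxy-N,2,3-trimethylbutanamide | COc1ccc(C[C@@H](C)[C@@H](C)C(=O)N(C)OC)cc1OC | intermediate
11 | 4-bromo-2,6-dimethoxyphenol | COc1cc(Br)cc(OC)c1O | starting material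
12 | 2-(benzyloxy)-5-bromo-1,3-dimethoxybenzene | COc1cc(Br)cc(OC)c1OCc1ccccc1 | intermediate
13 | [4-(benzyloxy)-3,5-dimethoxyphenyl]magnesium bromide | COc1cc([Mg]Br)cc(OC)c1OCc1ccccc1 | intermediate
14 | (2R,3R)-1-[4-(benzyloxy)-3,5-dimethoxyphenyl]-4-(3,4-dimethoxyphenyl)-2,3-dimethylbutan-1-one | COc1ccc(C[C@@H](C)[C@@H](C)C(=O)c2cc(OC)c(OCc3ccccc3)c(OC)c2)cc1OC | intermediate
15 | (2R,3R)-4-(3,4-dimethoxyphenyl)-1-(4-hydroxy-3,5-dimethoxyphenyl)-2,3-dimethylbutan-1-one | COc1ccc(C[C@@H](C)[C@@H](C)C(=O)c2cc(OC)c(O)c(OC)c2)cc1OC | intermediate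
16 | 4-[(2R,3R)-4-(3,4-dimethoxyphenyl)-1-hydroxy-2,3-dimethylbutyl]-2,6-dimethoxyphenol (both C1 epimers) | COc1ccc(C[C@@H](C)[C@@H](C)C(O)c2cc(OC)c(O)c(OC)c2)cc1OC | intermediate
17 | 4-[(2S,3R)-4-(3,4-dimethoxyphenyl)-2,3-dimethylbutyl]-2,6-dimethoxyphenol | COc1ccc(C[C@@H](C)[C@@H](C)Cc2cc(OC)c(O)c(OC)c2)cc1OC | intermediate
18 | 4-[(2R,3R)-4-(3,4-dimethoxyphenyl)-2,3-dimethylbutylidene]-2,6-dimethoxycyclohexa-2,5-dien-1-one | COc1ccc(C[C@@H](C)[C@@H](C)C=C2C=C(OC)C(=O)C(OC)=C2)cc1OC | intermediate
19 | 4-[(2S,3S)-4-(3,4-dimethoxyphenyl)-4-hydroxy-2,3-dimethylbutylidene]-2,6-dimethoxycyclohexa-2,5-dien-1-one (both C4 epimers) | COc1ccc(C(O)[C@@H](C)[C@@H](C)C=C2C=C(OC)C(=O)C(OC)=C2)cc1OC | intermediate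
20 | (2R,3S,4R,5R)-2-(3,4-dimethoxyphenyl)-5-(4-hydroxy-3,5-dimethoxyphenyl)-3,4-dimethyloxolane | COc1ccc([C@@H]2O[C@@H](c3cc(OC)c(O)c(OC)c3)[C@H](C)[C@@H]2C)cc1OC | intermediate
21 | (2S,3S,4R,5R)-2-(3,4-dimethoxyphenyl)-5-(4-hydroxy-3,5-dimethoxyphenyl)-3,4-dimethyloxolane | COc1ccc([C@H]2O[C@@H](c3cc(OC)c(O)c(OC)c3)[C@H](C)[C@@H]2C)cc1OC | target

**Step count**

Total: 8 steps. Longest linear sequence: 7 steps (steps 1, 2, 3, 4, 6, 7, 8); step 5 is a one-step branch.

**Steps most likely to fail**

**Step 8.** The one-pot combination of the two oxidations on two different rings is the unproven part of the route. Three processes may defeat it: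
- DDQ may re-oxidise the freed phenol of the product, or the veratryl carbinol, faster than it abstracts hydride from C2, which leads to over-oxidised ring-opened ketones.
- The C2 cation or the quinone methide may be captured by the other arene (aryltetralin formation) or may lose the C3 proton, during the oxidation or during the acid stage.
- Equilibration at C2 may stay incomplete.

**Step 2.** The catalyst may discriminate poorly between the two enantiotopic carbonyls, transmetallation from the electron-rich arylzinc may be slow, or the centre next to the new ketone may enolise.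

The fallback sets out from anhydride 2 and comes back at Weinreb amide 10. Methanolysis of 2 mediated by a cinchona alkaloid (quinidine or quinine, whichever opens the carbonyl next to the (R)-methine; MeOH, toluene, −55 °C) should give the hemiester (2S,3R)-4-methoxy-2,3-dimethyl-4-oxobutanoic acid F1. EtSH, DCC and catalytic DMAP convert it into the thioester methyl (2R,3S)-4-(ethylsulfanyl)-2,3-dimethyl-4-oxobutanoate F2. Fukuyama coupling of F2 with arylzinc 5 (PdCl2(PPh3)2, THF–toluene, rt) gives the keto ester methyl (2R,3S)-4-(3,4-dimethoxyphenyl)-2,3-dimethyl-4-oxobutanoate F3. Hydrogenolysis as in step 3 gives methyl (2R,3R)-4-(3,4-dimethoxyphenyl)-2,3-dimethylbutanoate F4, and MeNH(OMe)·HCl with i-PrMgCl (THF, −20 °C) turns this ester directly into 10.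

**Step 7.** Deoxygenation may stall at the benzylic alcohol once the phenol is freed, or the carbinol may ionise and close onto the veratryl ring before it is hydrogenolysed.

The fallback sets out from ketone 14 and comes back at 17. TsNHNH2 (EtOH, cat. AcOH) gives the tosylhydrazone N'-[(2R,3R)-1-[4-(benzyloxy)-3,5-dimethoxyphenyl]-4-(3,4-dimethoxyphenyl)-2,3-dimethylbutylidene]-4-methylbenzenesulfonohydrazide F5. Catecholborane (CHCl3, 0 °C), then NaOAc·3H2O at reflux, reduces it without a cationic intermediate to 2-(benzyloxy)-5-[(2S,3R)-4-(3,4-dimethoxyphenyl)-2,3-dimethylbutyl]-1,3-dimethoxybenzene F6. Neutral hydrogenolysis (H2, Pd/C, EtOAc) then gives 17.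

**Further compounds**

F1 | step 2 | (2S,3R)-4-methoxy-2,3-dimethyl-4-oxobutanoic acid | OC(=O)[C@@H](C)[C@@H](C)C(=O)OC
F2 | step 2 | methyl (2R,3S)-4-(ethylsulfanyl)-2,3-dimethyl-4-oxobutanoate | CCSC(=O)[C@@H](C)[C@@H](C)C(=O)OC
F3 | step 2 | methyl (2R,3S)-4-(3,4-dimethoxyphenyl)-2,3-dimethyl-4-oxobutanoate | COc1ccc(C(=O)[C@@H](C)[C@@H](C)C(=O)OC)cc1OC
F4 | step 2 | methyl (2R,3R)-4-(3,4-dimethoxyphenyl)-2,3-dimethylbutanoate | COc1ccc(C[C@@H](C)[C@@H](C)C(=O)OC)cc1OC
F5 | step 7 | N'-[(2R,3R)-1-[4-(benzyloxy)-3,5-dimethoxyphenyl]-4-(3,4-dimethoxyphenyl)-2,3-dimethylbutylidene]-4-methylbenzenesulfonohydrazide | COc1ccc(C[C@@H](C)[C@@H](C)C(=NNS(=O)(=O)c2ccc(C)cc2)c2cc(OC)c(OCc3ccccc3)c(OC)c2)cc1OC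
F6 | step 7 | 2-(benzyloxy)-5-[(2S,3R)-4-(3,4-dimethoxyphenyl)-2,3-dimethylbutyl]-1,3-dimethoxybenzene | COc1ccc(C[C@@H](C)[C@@H](C)Cc2cc(OC)c(OCc3ccccc3)c(OC)c2)cc1OC
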